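The numbers stand for no real mixture.

The target in these flasks is made from substrate and also eaten by substrate, and that gives each flask a ceiling.

- Monday's: substrate 0.51 M; solid reagent 0.800 equiv; time 6.0 min
- Thursday's: substrate 0.51 M; solid reagent 0.800 equiv; time 8.0 min

    substrate ⇌ tight pair (K1 = 0.00868, k1 = 0.00696 /s)
    tight pair ⇌ loose pair (K2 = 0.041, k2 = 0.735 /s)
    coupling partner + tight pair → target (k3 = 0.839 /M/s)
    coupling partner + loose pair → isomer of the product (k4 = 0.642 /M/s)
    solid reagent ⇌ coupling partner, rate k5*(cs5 - [coupling partner]) while solid is left; crystals form when [coupling partner] > cs5 (cs5 = 0.22 M, k5 = 0.0250 /s)
    substrate + target → side product (k6 = 0.00924 /M/s)

- percentages count the substrate that a species holds: one side product counts as two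
- solid, in amounts per volume of the solution: solid reagent
- at the start none of the solid reagent is in solution
- run time (Monday's): 6.0 min

- which of the two there is more of at the end, counted by the substrate in each, Monday's (target / side product)
- which of the two there is more of at the end, counted by the substrate in each, Thursday's (target / side product)
- target at the end, in percent of the substrate charged, Monday's
- target at the end, in percent of the substrate charged, Thursday's

We reckon by hand first. The tight pair relaxes with a half-life of 0.857 s, far shorter than the run, so we hold it steady; the first step runs back at 0.802 /s. We drop the path through the loose pair, because its weight 0.0263 /M/s is far smaller than the constant of the tight pair's coupling. The solid answers with a time constant of 40.0 s, and capture of the tight pair holds c(coupling partner) near 0.193 M. Substrate then goes to target with a pseudo-first-order constant φ = 0.00117 /s, and with κ the side reaction's constant: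

dc(target)/dt = c(substrate) × (φ − κ c(target))

Substrate stands outside the bracket. We call φ/κ the ceiling 0.127 M: the c(target) at which making and eating balance. It is 24.9% of the charge. Side product counts double, so at a third of the ceiling, 8.29% of the charge, the two gain substrate alike. That parity is our zero, and above it side product gains faster.

Now the settings. Time: target climbs towards the ceiling as a first-order lag, with a half-life of 2.5 min by the side reaction alone at charged substrate, lengthening as substrate falls; one lag unit is one time constant of that lag. Taking substrate's loss constant halfway between φ and twice φ, and averaging substrate over the run, we get 1.30 lag units on Monday's and 1.62 on Thursday's. That gives target 18.1% and 19.9%, against side product 28.4% and 40.6%, so side product leads on both days . Substrate: more of it shortens the lag but lowers the ceiling as a percentage of the charge, so the two pull opposite ways. Solid reagent: the charge of 0.408 M stands above the solubility, but coupling uses it up as well, and by hand a charge too small to hold the plateau lowers the ceiling.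

The forecast gives side product for Monday's and side product for Thursday's, with target 17.7% and 19.7%, a little below our figures . Its grounds: “the side reaction is comparable to target formation”.

The simulation gives Monday's target 17.6% and side product 25.2%, and Thursday's target 19.7% and side product 35.6%. Moved by a factor of 1.3, the settings shift Thursday's target in this order: substrate (3.3 points), then solid reagent (2.2 points), then time (1.9 points). Thursday's target has moved by 6 points at 0.472 equiv of solid reagent, yet stays within that up to at least 6.4 equiv.

Reading Monday's c(coupling partner) of 0.204 M at the end puts the ceiling at 26.0% of the charge, and target stands below it. The neighbouring flask, Monday's with 0.200 equiv of solid reagent, stands at the same time with c(coupling partner) at 0.0337 M. The same reckoning, on that end value, gives a ceiling of 5.03%. That flask's target reads 6.05%, above its ceiling, with side product at 13.9% and 79% of the substrate still there.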